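**Retrosynthetic overview**

1. The last skeletal bond is C1′–C2′, between the side-chain methylene on the oxolane and the dione carbon. It is made by reductive Knoevenagel alkylation of (S)-4-silyloxycyclohexane-1,3-dione with an oxolane-2-carbaldehyde, followed by desilylation.
2. The feature the strategy rests on: in the oxolane (O1, C2, C3, C4, C5) the exocyclic carbon C1′ sits on C2, which carries the ring oxygen and is flanked by the methyl carbinol C3. O1–C2 and C1′ therefore map onto a six-membered enol ether O1–C1′=C2 (a 4-methyl-3,4-dihydro-2H-pyran-4-ol). Its oxidative ring contraction moves O1 from C1′ to C2 and releases C1′ as an aldehyde acetal.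
3. The dihydropyran comes from 6-endo cycloisomerisation of an ynediol (O1–C1′ bond). The alkyne is made from a γ-lactol by Ohira–Bestmann homologation.
4. The tertiary carbinol is taken from (S)-citramalic acid. The allylic carbinol is set by CBS reduction of an enone made by Negishi acylation with the (E)-alkenylzinc derived from 6-methylhept-5-en-2-one.
5. Ring order: the cyclohexane ring is bought (3-methoxycyclohex-2-en-1-one, hydroxylated and resolved); then dihydropyran; then oxolane by contraction. The dioxolanone and γ-lactone are temporary rings.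

Key step: step 10

Assumption: the target SMILES shows one enol tautomer of a 2-substituted 4-hydroxycyclohexane-1,3-dione; the enol tautomers interconvert, so the route aims at this dione and does not try to fix the tautomer.

Assumption: in step 13 the lipase is taken to follow the usual size rule for secondary alcohols with the carbonyl-bearing carbon as the large group, so the (R)-alcohol is acetylated and the (S)-alcohol is recovered; the sense is to be confirmed before the material is carried on.

**Route**

Step 1
Reactants: 1 6-methylhept-5-en-2-one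
Product: 5 6-methylhept-5-en-1-yne, via lithium enolate 2 (not isolated), via enol phosphate 3 (not isolated), via lithium acetylide 4 (not isolated)
Conditions: LiN(i-Pr)2 (1.05 equiv), THF, −78 °C; ClP(O)(OEt)2, −78 °C → rt; LiN(i-Pr)2 (2.3 equiv), THF, −78 °C → rt; H2O
Reagents that add atoms: none
Why: kinetic deprotonation on the methyl side, O-phosphorylation and double-base elimination of the terminal enol phosphate (methyl ketone to terminal alkyne conversion) should give the alkyne, which is held as its acetylide until the quench so that it does not isomerise.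

Step 2
Reactants: 5 6-methylhept-5-en-1-yne
Product: 7 (1E)-1-iodo-2,6-dimethylhepta-1,5-diene, via alkenylalane 6 (not isolated)
Conditions: Me3Al (2 equiv), Cp2ZrCl2 (0.25 equiv), CH2Cl2, 0 °C → rt; I2, THF, −30 → 0 °C
Reagents that add atoms: trimethylaluminium C[Al](C)C; iodine II
Why: Negishi carboalumination adds methyl and aluminium syn across the terminal alkyne with aluminium at the terminus and leaves the trisubstituted alkene alone, and iodinolysis with retention fixes the E geometry.

Step 3
Reactants: 8 (S)-citramalic acid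
Product: 9 2-[(4S)-2,2,4-trimethyl-5-oxo-1,3-dioxolan-4-yl]acetic acid
Conditions: Me2C(OMe)2, p-TsOH·H2O (cat.), rt
Reagents that add atoms: 2,2-dimethoxypropane COC(C)(C)OC
Why: acid-catalysed transacetalisation ties the tertiary hydroxyl and its α-carboxyl into the five-membered dioxolanone (favoured over the six-membered dioxanone), leaving the β-carboxyl free and the quaternary stereocentre untouched.

Step 4
Reactants: 9 2-[(4S)-2,2,4-trimethyl-5-oxo-1,3-dioxolan-4-yl]acetic acid
Product: 10 2-[(4S)-2,2,4-trimethyl-5-oxo-1,3-dioxolan-4-yl]acetyl chloride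
Conditions: (COCl)2, DMF (cat.), CH2Cl2, 0 °C → rt; evaporate, use crude
Reagents that add atoms: oxalyl chloride O=C(Cl)C(=O)Cl
Why: acid chloride formation through the Vilsmeier intermediate is neutral and anhydrous, and no base is present that could expel the β-oxygen.

Step 5
Reactants: 7 (1E)-1-iodo-2,6-dimethylhepta-1,5-diene; 10 2-[(4S)-2,2,4-trimethyl-5-oxo-1,3-dioxolan-4-yl]acetyl chloride
Product: 13 (5S)-5-[(3E)-4,8-dimethyl-2-oxonona-3,7-dienyl]-2,2,5-trimethyl-1,3-dioxolan-4-one, via alkenyllithium 11 (not isolated), via alkenylzinc chloride 12 (not isolated)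
Conditions: 7, t-BuLi (2.05 equiv), Et2O, −78 °C; ZnCl2 (1.1 equiv), THF, −78 → 0 °C; then 10, Pd(PPh3)4 (5 mol%), THF, 0 °C → rt
Reagents that add atoms: none
Why: iodine–lithium exchange and transmetalation keep the E geometry, and the Negishi acylation (zerovalent palladium, oxidative addition of the acyl chloride) gives the enone because the non-basic alkenylzinc neither attacks the dioxolanone carbonyl nor triggers β-elimination.

Step 6
Reactants: 13 (5S)-5-[(3E)-4,8-dimethyl-2-oxonona-3,7-dienyl]-2,2,5-trimethyl-1,3-dioxolan-4-one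
Product: 15 (3S,5R)-5-[(1E)-2,6-dimethylhepta-1,5-dienyl]-3-hydroxy-3-methyloxolan-2-one, via hydroxy dioxolanone 14 (not isolated)
Conditions: (S)-Me-CBS oxazaborolidine (0.2 equiv), catecholborane (1.8 equiv), toluene, −78 °C; MeOH, pH 7 buffer; crude, DBU (0.2 equiv), CH2Cl2, rt
Reagents that add atoms: none
Why: CBS reduction with the (S)-oxazaborolidine should treat the alkenyl group as the large substituent and give the (R)-allylic alcohol (the sense of acetophenone to (R)-1-phenylethanol) without conjugate reduction or hydroboration, after which the γ-hydroxyl opens the activated dioxolanone by 5-exo-trig acyl transfer with loss of acetone; any C5 epimer is a diastereomer and is removed by chromatography at this stage.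

Step 7
Reactants: 15 (3S,5R)-5-[(1E)-2,6-dimethylhepta-1,5-dienyl]-3-hydroxy-3-methyloxolan-2-one
Product: 16 (3S,5R)-5-[(1E)-2,6-dimethylhepta-1,5-dienyl]-3-methyloxolane-2,3-diol (both anomers)
Conditions: i-Bu2AlH (2.3 equiv), CH2Cl2, −78 °C; aq. KNaC4H4O6 (potassium sodium tartrate)
Reagents that add atoms: none
Why: partial reduction of a lactone to the lactol, in which the first equivalent is taken by the tertiary hydroxyl and the resulting aluminium alkoxide chelates the tetrahedral intermediate against over-reduction at −78 °C.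

Step 8
Reactants: 16 (3S,5R)-5-[(1E)-2,6-dimethylhepta-1,5-dienyl]-3-methyloxolane-2,3-diol
Product: 17 (3S,5R,6E)-3,7,11-trimethyldodeca-6,10-dien-1-yne-3,5-diol
Conditions: MeC(O)C(N2)P(O)(OMe)2 (1.5 equiv), K2CO3, MeOH, 0 °C → rt
Reagents that add atoms: dimethyl (1-diazo-2-oxopropyl)phosphonate CC(=O)C(=[N+]=[N-])P(=O)(OC)OC
Why: Ohira–Bestmann homologation acts on the hydroxy aldehyde in equilibrium with the lactol; the aldehyde carbon is attached to a quaternary carbon, so nothing can epimerise, and the released C5 hydroxyl is the nucleophile of the next step.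

Step 9
Reactants: 17 (3S,5R,6E)-3,7,11-trimethyldodeca-6,10-dien-1-yne-3,5-diol
Product: 18 (2R,4S)-2-[(1E)-2,6-dimethylhepta-1,5-dienyl]-4-methyl-3,4-dihydro-2H-pyran-4-ol
Conditions: W(CO)6 (0.25 equiv), Et3N (3 equiv), THF, hν (350 nm), 60 °C
Reagents that add atoms: none
Why: photogenerated W(CO)5 converts the terminal alkyne into a tungsten vinylidene whose α-carbon is attacked by the C5 hydroxyl (tungsten-catalysed alkynol cycloisomerisation, 6-endo in outcome), and base-assisted protodemetalation of the oxacarbene gives the cyclic enol ether; the tertiary hydroxyl could only form a four-membered ring and both carbinol centres are untouched.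

Step 10
Reactants: 18 (2R,4S)-2-[(1E)-2,6-dimethylhepta-1,5-dienyl]-4-methyl-3,4-dihydro-2H-pyran-4-ol
Product: 20 (2R,3S,5R)-2-(dimethoxymethyl)-5-[(1E)-2,6-dimethylhepta-1,5-dienyl]-3-methyloxolan-3-ol, via iodonium adduct 19 (not isolated)
Conditions: PhI(OH)OTs (1.1 equiv), MeOH (20 equiv), 2,6-di-tert-butyl-4-methylpyridine (2.5 equiv), 3 Å MS, CH2Cl2, −40 → 0 °C
Reagents that add atoms: methanol CO
Why: PhI(OH)OTs is converted by methanol into a methoxy(phenyl)iodonium electrophile (trivalent iodine) that attacks the enol ether carbon C5 of the dihydropyran (O1, C2 dienyl, C3, C4 methyl carbinol, C5, C6) while methanol caps the C6 oxocarbenium ion to give adduct 19; with the C5–I bond equatorial the ring bond C6–O1 is antiperiplanar to it, and O1, pushed by the anomeric methoxy group, displaces iodobenzene with inversion through a bridged oxonium ion, after which methanol traps the exocyclic oxocarbenium ion at C6 (the future C1′) as the dimethyl acetal. The closest known reaction type is the oxidative ring contraction of glycals to 2,5-anhydroaldose acetals with PhI(OH)OTs or Tl(NO3)3 in methanol, which shares its stereoelectronics with the solvolytic contraction of equatorial pyranoside 2-sulfonates. The oxolane is not closed from an open chain but arises by a 1,2-shift of the ring oxygen (formally 3-exo-tet attack of O1 on C5 followed by C6–O1 cleavage), six-membered to five-membered. The one new stereocentre, oxolane C2, is fixed by the invertive shift at C5 of 19, so the iodane must enter cis to the axial tertiary hydroxyl and trans to the equatorial methyl; the free hydroxyl is expected to guide it there by hydrogen bonding or ligand exchange at iodine (as in hydroxyl-directed epoxidation and oxymercuration of cyclic allylic alcohols), the half-chair with dienyl and methyl equatorial keeps that C5–I bond equatorial, and an axial C5–I adduct has no antiperiplanar ring oxygen and cannot contract. Chemoselectivity for the enol ether over the two trisubstituted alkenes rests on its much higher nucleophilicity, the small excess of reagent and the low temperature. The hindered pyridine takes up the TsOH that is released so that the tertiary allylic alcohol does not ionise in a Ferrier-type process, and the low methanol concentration in CH2Cl2 preserves the directing hydrogen bond.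

Step 11
Reactants: 20 (2R,3S,5R)-2-(dimethoxymethyl)-5-[(1E)-2,6-dimethylhepta-1,5-dienyl]-3-methyloxolan-3-ol
Product: 23 (2R,3S,5R)-5-[(1E)-2,6-dimethylhepta-1,5-dienyl]-3-methyl-3-(triethylsilyloxy)oxolane-2-carbaldehyde, via silyl ether 21 (not isolated), via collidinium salt 22 (not isolated)
Conditions: Et3SiOTf (3.5 equiv), 2,4,6-collidine (5 equiv), CH2Cl2, 0 °C; H2O, 0 °C → rt
Reagents that add atoms: triethylsilyl triflate CC[Si](CC)(CC)OS(=O)(=O)C(F)(F)F; water O
Why: silyl triflate with a hindered pyridine silylates the tertiary hydroxyl and turns the dimethyl acetal into an N-(α-methoxyalkyl)pyridinium salt that water hydrolyses (non-acidic acetal cleavage), so the α-oxygenated acetal is unmasked without the aqueous acid that would protonate the trisubstituted alkenes or ionise the allylic C5–O1 bond.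

Step 12
Reactants: 24 3-methoxycyclohex-2-en-1-one
Product: 26 rac-6-hydroxy-3-methoxycyclohex-2-en-1-one, via potassium dienolate 25 (not isolated)
Conditions: KN(SiMe3)2 (1.1 equiv), THF, −78 °C; 2-(phenylsulfonyl)-3-phenyloxaziridine (1.3 equiv), −78 °C; aq. NH4Cl
Reagents that add atoms: 2-(phenylsulfonyl)-3-phenyloxaziridine O=S(=O)(c1ccccc1)N1OC1c1ccccc1
Why: kinetic deprotonation of the vinylogous ester occurs at C6 (α′), and oxygen transfer from the N-sulfonyloxaziridine to the cross-conjugated enolate (enolate α-hydroxylation) gives the α′-hydroxy enone.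

Step 13
Reactants: 26 rac-6-hydroxy-3-methoxycyclohex-2-en-1-one
Product: 27 (S)-6-hydroxy-3-methoxycyclohex-2-en-1-one
Conditions: lipase PS (Burkholderia cepacia), vinyl acetate, t-BuOMe, 30 °C, stopped just past half conversion
Reagents that add atoms: none
Why: lipase-catalysed irreversible transesterification (kinetic resolution of a secondary alcohol) should acetylate the (R)-alcohol and leave the (S)-alcohol, which is separated from the acetate by chromatography and checked by chiral HPLC.

Step 14
Reactants: 27 (S)-6-hydroxy-3-methoxycyclohex-2-en-1-one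
Product: 28 (S)-6-(tert-butyldimethylsilyloxy)-3-methoxycyclohex-2-en-1-one
Conditions: t-BuMe2SiCl, imidazole, DMF, rt
Reagents that add atoms: tert-butyldimethylsilyl chloride CC(C)(C)[Si](C)(C)Cl
Why: silylation of a secondary alcohol under a base too weak to enolise the α′-stereocentre.

Step 15
Reactants: 28 (S)-6-(tert-butyldimethylsilyloxy)-3-methoxycyclohex-2-en-1-one
Product: 29 (4S)-4-(tert-butyldimethylsilyloxy)cyclohexane-1,3-dione
Conditions: 1 M HCl, THF, 0 °C → rt
Reagents that add atoms: water O
Why: acid hydrolysis of the vinylogous methyl ester (addition of water at C3 and loss of methanol) is fast under conditions that a secondary silyl ether next to a carbonyl survives, and the product rests as its enol, so C4 is not enolised.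

Step 16
Reactants: 23 (2R,3S,5R)-5-[(1E)-2,6-dimethylhepta-1,5-dienyl]-3-methyl-3-(triethylsilyloxy)oxolane-2-carbaldehyde; 29 (4S)-4-(tert-butyldimethylsilyloxy)cyclohexane-1,3-dione
Product: 31 (4S)-4-(tert-butyldimethylsilyloxy)-2-{[(2S,3S,5R)-5-[(1E)-2,6-dimethylhepta-1,5-dienyl]-3-methyl-3-(triethylsilyloxy)oxolan-2-yl]methyl}-3-hydroxycyclohex-2-en-1-one, via alkylidene dione 30 (not isolated)
Conditions: L-proline (0.2 equiv), Hantzsch ester (1.2 equiv), CH2Cl2, rt
Reagents that add atoms: none
Why: amine-catalysed Knoevenagel condensation gives a 2-alkylidene-1,3-dione that is reduced at once by hydride transfer from the Hantzsch ester (three-component reductive alkylation of 1,3-diones), so C1′ becomes the methylene before a second dione can add and no new stereocentre is formed.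

Step 17
Reactants: 31 (4S)-4-(tert-butyldimethylsilyloxy)-2-{[(2S,3S,5R)-5-[(1E)-2,6-dimethylhepta-1,5-dienyl]-3-methyl-3-(triethylsilyloxy)oxolan-2-yl]methyl}-3-hydroxycyclohex-2-en-1-one
Product: 32 (4S)-2-{[(2S,3S,5R)-5-[(1E)-2,6-dimethylhepta-1,5-dienyl]-3-hydroxy-3-methyloxolan-2-yl]methyl}-3,4-dihydroxycyclohex-2-en-1-one (CNP0194047.1)
Conditions: HF·pyridine, pyridine, THF, 0 °C → rt
Reagents that add atoms: none
Why: buffered fluoride desilylation removes the tertiary triethylsilyl and the secondary tert-butyldimethylsilyl ether together without acid strong enough to ionise the allylic ether or to close the tertiary hydroxyl onto the dione.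

**Compound list**

1 | 6-methylhept-5-en-2-one | CC(=O)CCC=C(C)C | starting material
2 | lithium 6-methylhepta-1,5-dien-2-olate | [Li]OC(=C)CCC=C(C)C | intermediate
3 | diethyl 6-methylhepta-1,5-dien-2-yl phosphate | C=C(CCC=C(C)C)OP(=O)(OCC)OCC | intermediate
4 | (6-methylhept-5-en-1-ynyl)lithium | [Li]C#CCCC=C(C)C | intermediate
5 | 6-methylhept-5-en-1-yne | C#CCCC=C(C)C | intermediate
6 | [(1E)-2,6-dimethylhepta-1,5-dienyl]dimethylalane | C[Al](C)/C=C(\C)CCC=C(C)C | intermediate
7 | (1E)-1-iodo-2,6-dimethylhepta-1,5-diene | I/C=C(\C)CCC=C(C)C | intermediate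
8 | (S)-citramalic acid | C[C@](O)(CC(=O)O)C(=O)O | starting material
9 | 2-[(4S)-2,2,4-trimethyl-5-oxo-1,3-dioxolan-4-yl]acetic acid | C[C@@]1(CC(=O)O)OC(C)(C)OC1=O | intermediate
10 | 2-[(4S)-2,2,4-trimethyl-5-oxo-1,3-dioxolan-4-yl]acetyl chloride | C[C@@]1(CC(=O)Cl)OC(C)(C)OC1=O | intermediate
11 | [(1E)-2,6-dimethylhepta-1,5-dienyl]lithium | [Li]/C=C(\C)CCC=C(C)C | intermediate
12 | chloro[(1E)-2,6-dimethylhepta-1,5-dienyl]zinc | Cl[Zn]/C=C(\C)CCC=C(C)C | intermediate
13 | (5S)-5-[(3E)-4,8-dimethyl-2-oxonona-3,7-dienyl]-2,2,5-trimethyl-1,3-dioxolan-4-one | C[C@@]1(CC(=O)/C=C(\C)CCC=C(C)C)OC(C)(C)OC1=O | intermediate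
14 | (5S)-5-[(2R,3E)-2-hydroxy-4,8-dimethylnona-3,7-dienyl]-2,2,5-trimethyl-1,3-dioxolan-4-one | C[C@@]1(C[C@@H](O)/C=C(\C)CCC=C(C)C)OC(C)(C)OC1=O | intermediate
15 | (3S,5R)-5-[(1E)-2,6-dimethylhepta-1,5-dienyl]-3-hydroxy-3-methyloxolan-2-one | C[C@]1(O)C[C@H](/C=C(\C)CCC=C(C)C)OC1=O | intermediate
16 | (3S,5R)-5-[(1E)-2,6-dimethylhepta-1,5-dienyl]-3-methyloxolane-2,3-diol (both anomers) | C[C@]1(O)C[C@H](/C=C(\C)CCC=C(C)C)OC1O | intermediate
17 | (3S,5R,6E)-3,7,11-trimethyldodeca-6,10-dien-1-yne-3,5-diol | C#C[C@@](C)(O)C[C@@H](O)/C=C(\C)CCC=C(C)C | intermediate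
18 | (2R,4S)-2-[(1E)-2,6-dimethylhepta-1,5-dienyl]-4-methyl-3,4-dihydro-2H-pyran-4-ol | CC(C)=CCC/C(C)=C/[C@H]1C[C@](C)(O)C=CO1 | intermediate
19 | [(3S,4S,6R)-6-[(1E)-2,6-dimethylhepta-1,5-dienyl]-4-hydroxy-2-methoxy-4-methyloxan-3-yl](phenyl)iodonium tosylate (both C2 epimers) | CC(C)=CCC/C(C)=C/[C@H]1C[C@](C)(O)[C@H]([I+]c2ccccc2)C(OC)O1.[O-]S(=O)(=O)c1ccc(C)cc1 | intermediate
20 | (2R,3S,5R)-2-(dimethoxymethyl)-5-[(1E)-2,6-dimethylhepta-1,5-dienyl]-3-methyloxolan-3-ol | CC(C)=CCC/C(C)=C/[C@H]1C[C@](C)(O)[C@H](C(OC)OC)O1 | intermediate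
21 | {[(2R,3S,5R)-2-(dimethoxymethyl)-5-[(1E)-2,6-dimethylhepta-1,5-dienyl]-3-methyloxolan-3-yl]oxy}triethylsilane | CC(C)=CCC/C(C)=C/[C@H]1C[C@](C)(O[Si](CC)(CC)CC)[C@H](C(OC)OC)O1 | intermediate
22 | 1-{[(2R,3S,5R)-5-[(1E)-2,6-dimethylhepta-1,5-dienyl]-3-methyl-3-(triethylsilyloxy)oxolan-2-yl](methoxy)methyl}-2,4,6-trimethylpyridinium triflate (both epimers at the N,O-acetal carbon) | CC(C)=CCC/C(C)=C/[C@H]1C[C@](C)(O[Si](CC)(CC)CC)[C@H](C(OC)[n+]2c(C)cc(C)cc2C)O1.[O-]S(=O)(=O)C(F)(F)F | intermediate
23 | (2R,3S,5R)-5-[(1E)-2,6-dimethylhepta-1,5-dienyl]-3-methyl-3-(triethylsilyloxy)oxolane-2-carbaldehyde | CC(C)=CCC/C(C)=C/[C@H]1C[C@](C)(O[Si](CC)(CC)CC)[C@H](C=O)O1 | intermediate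
24 | 3-methoxycyclohex-2-en-1-one | COC1=CC(=O)CCC1 | starting material
25 | potassium 3-methoxycyclohexa-1(6),2-dien-1-olate | COC1=CC(O[K])=CCC1 | intermediate
26 | rac-6-hydroxy-3-methoxycyclohex-2-en-1-one | COC1=CC(=O)C(O)CC1 | intermediate
27 | (S)-6-hydroxy-3-methoxycyclohex-2-en-1-one | COC1=CC(=O)[C@@H](O)CC1 | intermediate
28 | (S)-6-(tert-butyldimethylsilyloxy)-3-methoxycyclohex-2-en-1-one | COC1=CC(=O)[C@@H](O[Si](C)(C)C(C)(C)C)CC1 | intermediate
29 | (4S)-4-(tert-butyldimethylsilyloxy)cyclohexane-1,3-dione | O=C1CC(=O)[C@@H](O[Si](C)(C)C(C)(C)C)CC1 | intermediate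
30 | (4S)-4-(tert-butyldimethylsilyloxy)-2-{[(2S,3S,5R)-5-[(1E)-2,6-dimethylhepta-1,5-dienyl]-3-methyl-3-(triethylsilyloxy)oxolan-2-yl]methylidene}cyclohexane-1,3-dione | CC(C)=CCC/C(C)=C/[C@H]1C[C@](C)(O[Si](CC)(CC)CC)[C@H](C=C2C(=O)CC[C@H](O[Si](C)(C)C(C)(C)C)C2=O)O1 | intermediate
31 | (4S)-4-(tert-butyldimethylsilyloxy)-2-{[(2S,3S,5R)-5-[(1E)-2,6-dimethylhepta-1,5-dienyl]-3-methyl-3-(triethylsilyloxy)oxolan-2-yl]methyl}-3-hydroxycyclohex-2-en-1-one | CC(C)=CCC/C(C)=C/[C@H]1C[C@](C)(O[Si](CC)(CC)CC)[C@H](CC2=C(O)[C@@H](O[Si](C)(C)C(C)(C)C)CCC2=O)O1 | intermediate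
32 | (4S)-2-{[(2S,3S,5R)-5-[(1E)-2,6-dimethylhepta-1,5-dienyl]-3-hydroxy-3-methyloxolan-2-yl]methyl}-3,4-dihydroxycyclohex-2-en-1-one (CNP0194047.1) | CC(C)=CCC/C(C)=C/[C@H]1C[C@](C)(O)[C@H](CC2=C(O)[C@@H](O)CCC2=O)O1 | target

**Step count and risks**

Total step count: 17. Longest linear sequence: 11 steps (steps 3–11, 16 and 17 from 8; the same length from 1 through steps 1, 2, 5–11, 16 and 17).

The three steps most likely to fail:

1. Step 10. The iodane may add to the face of the enol ether away from the hydroxyl, which gives an adduct that cannot contract. The tertiary allylic alcohol may ionise. The C3–C4 ring bond, which is also antiperiplanar to the leaving group, may migrate in place of O1 under the push of the free hydroxyl. Fallback: set out from 18 and separate the oxidation from the shift. VO(acac)2 (cat.), t-BuOOH, CH2Cl2, 0 °C with methanol present should epoxidise only the enol ether, on the face of the tertiary hydroxyl (hydroxyl-directed epoxidation; the other alkenes carry no directing group). Methanol then opens the 1,2-anhydro intermediate at the anomeric carbon to give (2S,3S,4S,6R)-6-[(1E)-2,6-dimethylhepta-1,5-dienyl]-2-methoxy-4-methyloxane-3,4-diol F1. Tf2O, pyridine, CH2Cl2, −30 °C should sulfonylate the secondary, equatorial hydroxyl in preference to the tertiary one and give (2S,3S,4S,6R)-6-[(1E)-2,6-dimethylhepta-1,5-dienyl]-4-hydroxy-2-methoxy-4-methyloxan-3-yl trifluoromethanesulfonate F2. Warming F2 in methanol with 2,6-lutidine should bring about the same antiperiplanar shift of the ring oxygen with inversion (solvolytic ring contraction of an equatorial pyranoside 2-sulfonate) and comes back to the route at 20.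

2. Step 11. The silyl triflate may ionise the allylic C5–O1 bond, the α-oxygenated acetal may resist activation, or the aldehyde may epimerise at C2 during hydrolysis of the pyridinium salt. Fallback: set out from 18 and avoid the acetal stage. The same ring contraction run with PhI(OH)OTs and NaHCO3 in MeCN–H2O at 0 °C lets water instead of methanol capture both oxocarbenium ions and should give (2R,3S,5R)-5-[(1E)-2,6-dimethylhepta-1,5-dienyl]-3-hydroxy-3-methyloxolane-2-carbaldehyde F3 directly (known for glycals in aqueous acetonitrile). Et3SiOTf, 2,6-lutidine, CH2Cl2, −78 °C then silylates the tertiary hydroxyl and comes back to the route at 23.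

3. Step 9. Closure may go exo to the 2-methyleneoxolane, or the free propargylic hydroxyl may bind and deactivate the tungsten catalyst. Fallback: set out from 17 and reach the enol ether by dehydration instead of cycloisomerisation. Hydroboration of the terminal alkyne with Cy2BH (excess, THF, 0 °C; the trisubstituted alkenes are too hindered to react) and oxidation with NaBO3·4H2O should give the aldehyde, which closes onto the C5 hydroxyl as (4S,6R)-6-[(1E)-2,6-dimethylhepta-1,5-dienyl]-4-methyloxane-2,4-diol F4. MsCl, Et3N, CH2Cl2, −40 °C → reflux then eliminates the anomeric sulfonate (lactol to glycal dehydration of a 2-deoxy sugar) and comes back to the route at 18.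

Further compounds
F1 | step 10 | (2S,3S,4S,6R)-6-[(1E)-2,6-dimethylhepta-1,5-dienyl]-2-methoxy-4-methyloxane-3,4-diol | CC(C)=CCC/C(C)=C/[C@H]1C[C@](C)(O)[C@H](O)[C@@H](OC)O1
F2 | step 10 | (2S,3S,4S,6R)-6-[(1E)-2,6-dimethylhepta-1,5-dienyl]-4-hydroxy-2-methoxy-4-methyloxan-3-yl trifluoromethanesulfonate | CC(C)=CCC/C(C)=C/[C@H]1C[C@](C)(O)[C@H](OS(=O)(=O)C(F)(F)F)[C@@H](OC)O1
F3 | step 11 | (2R,3S,5R)-5-[(1E)-2,6-dimethylhepta-1,5-dienyl]-3-hydroxy-3-methyloxolane-2-carbaldehyde | CC(C)=CCC/C(C)=C/[C@H]1C[C@](C)(O)[C@H](C=O)O1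
F4 | step 9 | (4S,6R)-6-[(1E)-2,6-dimethylhepta-1,5-dienyl]-4-methyloxane-2,4-diol (both anomers) | CC(C)=CCC/C(C)=C/[C@H]1C[C@](C)(O)CC(O)O1
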